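## Retrosynthetic overview

1. The target is a 3,3′-linked biflavanone. The liquiritigenin half has ring A, pyranone ring C (O1, C2, C3, C4) and the 4-hydroxyphenyl ring B on C2. The naringenin half has rings A′, C′, B′ (primed locants). Configuration is 2S,3R,2′S,3′R, i.e. 2,3-trans in both pyranone rings.
2. Enabling feature: C2 and C2′ each carry a ring oxygen (O1, O1′) and a para-oxygenated phenyl ring (B, B′), so each is the CH of a 4-alkoxybenzyl aryl ether that an oxidant can turn into a cation. C3 and C3′ are the alpha-carbons of the C4 and C4′ aryl ketones (enol nucleophiles, epimerizable). Apart from the 5′-OH the halves are related by a twofold axis through C3–C3′.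
3. Key disconnection: the C2–C3 bond of ring C and the C2′–C3′ bond of ring C′ are cut together. This unravels both pyranones to an achiral open-chain 1,4-diarylbutane-1,4-dione whose two ortho-oxygens carry 4-(benzyloxy)benzyl groups. Forward, one twofold enantioselective dehydrogenative enol–oxocarbenium cyclization (DDQ, chiral phosphoric acid) closes ring C′, then ring C, and creates all four stereocentres.
4. The diketone comes from C3–C3′ bond formation (lithium enolate of one aryl methyl ketone plus the alpha-bromoketone of the other). Both ketones come from benzyl-protected hydroxyacetophenones by O-alkylation with 4-(benzyloxy)benzyl chloride.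
5. Ring order: rings A, A′, B, B′ are bought; rings C′ and C are formed in the key step; one hydrogenolysis then frees the five phenols.

Key step: step 5

Assumption: the three aromatic building blocks are taken as commercial; the sense of induction of the phosphoric acid must be found by experiment (the enantiomer that furnishes the 2S,2′S series is the one used); the intermediates of the key step are drawn for closure of ring C′ before ring C, the reverse order leading to the same product.

## Route

Step 1
Reactants: 1 1-[4-(benzyloxy)-2-hydroxyphenyl]ethan-1-one; 2 1-(benzyloxy)-4-(chloromethyl)benzene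
Product: 3 1-[4-(benzyloxy)-2-{[4-(benzyloxy)phenyl]methoxy}phenyl]ethan-1-one
Conditions: K2CO3, DMF, 60 °C
Reagents that add atoms: none
Why: Williamson ether synthesis, in which the phenoxide of the chelated ortho-hydroxy ketone should displace the reactive benzylic chloride and so install the carbon that becomes C2 on the oxygen that becomes O1.

Step 2
Reactants: 4 1-[2,4-bis(benzyloxy)-6-hydroxyphenyl]ethan-1-one; 2 1-(benzyloxy)-4-(chloromethyl)benzene
Product: 5 1-[2,4-bis(benzyloxy)-6-{[4-(benzyloxy)phenyl]methoxy}phenyl]ethan-1-one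
Conditions: K2CO3, DMF, 80 °C
Reagents that add atoms: none
Why: Williamson ether synthesis on the only free, hydrogen-bonded ortho-phenol, so that the future O1′ alone receives the future C2′ while the two benzyl ethers already mark the later 5′- and 7′-hydroxyls.

Step 3
Reactants: 3 1-[4-(benzyloxy)-2-{[4-(benzyloxy)phenyl]methoxy}phenyl]ethan-1-one
Product: 7 2-bromo-1-[4-(benzyloxy)-2-{[4-(benzyloxy)phenyl]methoxy}phenyl]ethan-1-one, via silyl enol ether 6 (not isolated)
Conditions: LiN(SiMe3)2, Me3SiCl, THF, −78 °C; then N-bromosuccinimide, −78 to 0 °C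
Reagents that add atoms: N-bromosuccinimide, O=C1CCC(=O)N1Br
Why: Electrophilic alpha-bromination of a preformed trimethylsilyl enol ether, which should react with N-bromosuccinimide far faster than the alkoxy-substituted rings and under neutral conditions that spare the acid-labile 4-(benzyloxy)benzyl ether.

Step 4
Reactants: 5 1-[2,4-bis(benzyloxy)-6-{[4-(benzyloxy)phenyl]methoxy}phenyl]ethan-1-one; 7 2-bromo-1-[4-(benzyloxy)-2-{[4-(benzyloxy)phenyl]methoxy}phenyl]ethan-1-one
Product: 9 1-[4-(benzyloxy)-2-{[4-(benzyloxy)phenyl]methoxy}phenyl]-4-[2,4-bis(benzyloxy)-6-{[4-(benzyloxy)phenyl]methoxy}phenyl]butane-1,4-dione, via lithium enolate 8 (not isolated)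
Conditions: LiN(SiMe3)2, THF, −78 °C; then 7, −78 to 0 °C
Reagents that add atoms: none
Why: Enolate alkylation (SN2 at the primary phenacyl bromide) should form the C3–C3′ bond, the di-ortho-substituted enolate being unable to self-condense and the low temperature limiting proton transfer and carbonyl addition.

Step 5
Reactants: 9 1-[4-(benzyloxy)-2-{[4-(benzyloxy)phenyl]methoxy}phenyl]-4-[2,4-bis(benzyloxy)-6-{[4-(benzyloxy)phenyl]methoxy}phenyl]butane-1,4-dione
Product: 14 (2S,3R,2′S,3′R)-7,5′,7′-tris(benzyloxy)-2,2′-bis[4-(benzyloxy)phenyl]-3,3′-bichroman-4,4′-dione, via oxocarbenium ion 10 (not isolated), via mono-flavanone 11 (not isolated), via oxocarbenium ion 12 (not isolated), via C3-epimer mixture 13 (not isolated)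
Conditions: 2,3-dichloro-5,6-dicyano-1,4-benzoquinone (DDQ, 2.4 equiv), 3,3′-bis(2,4,6-triisopropylphenyl)-1,1′-binaphthyl-2,2′-diyl hydrogen phosphate (20 mol %, enantiomer that gives 2S,2′S), 4 Å molecular sieves, ClCH2CH2Cl, −20 to 25 °C; filtration through basic Al2O3; then Et3N, CH2Cl2, 25 °C
Reagents that add atoms: none
Why: Proposed new method: DDQ removes hydride from each ArO–CH2 carbon that carries the 4-(benzyloxy)phenyl ring (first on the more electron-rich trialkoxyphenyl half); the resulting aryl-oxocarbenium ions 10 and 12 are ion-paired with the phosphate of the acid, which also generates and hydrogen-bonds the enol of the neighbouring C4′ or C4 ketone, and the enol carbon C3′, then C3, attacks C2′, then C2. The closest known reaction types are the DDQ-mediated oxidative cyclization of 4-methoxybenzyl ethers onto tethered enol nucleophiles and the cross-dehydrogenative coupling of benzylic ethers with ketones, together with chiral-phosphate-controlled C–C recombination of enol/onium ion pairs (Petasis–Ferrier-type rearrangements, quinone methide additions); new are the aryl ether substrate, the twofold closure and the enantiocontrol. Ring C′ and ring C are each closed in a 6-(enolendo)-endo-trig mode, with both the O1=C2 cation and the C3=C4 enol inside the forming pyranone. C2′ and C2 (both S) are set by the catalyst through face-selective attack within the hydrogen-bonded ion pair, and because two events obey the same control the minor sense should be diverted largely into the separable 2S,2′R diastereomer; C3′ and C3 (both R) are set by thermodynamic control, the Et3N equilibration through the enol(ate)s placing each C3 substituent trans (diequatorial) to the fixed C2 aryl group. The step needs oxidation at only the two 4-(benzyloxy)benzyl CH2 groups among seven benzylic ether CH2 groups, secured because only these give a para-oxygen-stabilized cation, and it needs C- rather than O-capture, secured because capture by the carbonyl oxygen is reversible under the acid while C–C bond formation is not. Molecular sieves should suppress hydrolysis of the cations and the low temperature should avoid dehydrogenation of the products to flavones.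

Step 6
Reactants: 14 (2S,3R,2′S,3′R)-7,5′,7′-tris(benzyloxy)-2,2′-bis[4-(benzyloxy)phenyl]-3,3′-bichroman-4,4′-dione
Product: 15 (2S,3R,2′S,3′R)-7,5′,7′-trihydroxy-2,2′-bis(4-hydroxyphenyl)-3,3′-bichroman-4,4′-dione (CNP0138443.1)
Conditions: H2 (1 atm), 10% Pd/C, THF–MeOH, 25 °C
Reagents that add atoms: none
Why: Hydrogenolysis of the five benzyl aryl ethers over palladium on carbon under neutral conditions, in which the ketones and the tertiary ring bonds C2–O1 and C2′–O1′ should survive so that the four stereocentres are carried unchanged.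

## Compound list

1 | 1-[4-(benzyloxy)-2-hydroxyphenyl]ethan-1-one | CC(=O)c1ccc(OCc2ccccc2)cc1O | starting material
2 | 1-(benzyloxy)-4-(chloromethyl)benzene (4-(benzyloxy)benzyl chloride) | ClCc1ccc(OCc2ccccc2)cc1 | starting material
3 | 1-[4-(benzyloxy)-2-{[4-(benzyloxy)phenyl]methoxy}phenyl]ethan-1-one | CC(=O)c1ccc(OCc2ccccc2)cc1OCc1ccc(OCc2ccccc2)cc1 | intermediate
4 | 1-[2,4-bis(benzyloxy)-6-hydroxyphenyl]ethan-1-one | CC(=O)c1c(O)cc(OCc2ccccc2)cc1OCc1ccccc1 | starting material
5 | 1-[2,4-bis(benzyloxy)-6-{[4-(benzyloxy)phenyl]methoxy}phenyl]ethan-1-one | CC(=O)c1c(OCc2ccccc2)cc(OCc2ccccc2)cc1OCc1ccc(OCc2ccccc2)cc1 | intermediate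
6 | {[1-(4-(benzyloxy)-2-{[4-(benzyloxy)phenyl]methoxy}phenyl)ethenyl]oxy}trimethylsilane | C=C(O[Si](C)(C)C)c1ccc(OCc2ccccc2)cc1OCc1ccc(OCc2ccccc2)cc1 | intermediate
7 | 2-bromo-1-[4-(benzyloxy)-2-{[4-(benzyloxy)phenyl]methoxy}phenyl]ethan-1-one | BrCC(=O)c1ccc(OCc2ccccc2)cc1OCc1ccc(OCc2ccccc2)cc1 | intermediate
8 | lithium 1-[2,4-bis(benzyloxy)-6-{[4-(benzyloxy)phenyl]methoxy}phenyl]ethen-1-olate | [Li]OC(=C)c1c(OCc2ccccc2)cc(OCc2ccccc2)cc1OCc1ccc(OCc2ccccc2)cc1 | intermediate
9 | 1-[4-(benzyloxy)-2-{[4-(benzyloxy)phenyl]methoxy}phenyl]-4-[2,4-bis(benzyloxy)-6-{[4-(benzyloxy)phenyl]methoxy}phenyl]butane-1,4-dione | O=C(CCC(=O)c1c(OCc2ccccc2)cc(OCc2ccccc2)cc1OCc1ccc(OCc2ccccc2)cc1)c1ccc(OCc2ccccc2)cc1OCc1ccc(OCc2ccccc2)cc1 | intermediate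
10 | aryl-oxocarbenium ion of 9 at the trialkoxyphenyl half (phosphate ion pair, cation shown) | O=C(CCC(=O)c1c(OCc2ccccc2)cc(OCc2ccccc2)cc1[O+]=Cc1ccc(OCc2ccccc2)cc1)c1ccc(OCc2ccccc2)cc1OCc1ccc(OCc2ccccc2)cc1 | intermediate
11 | (2S)-5,7-bis(benzyloxy)-2-[4-(benzyloxy)phenyl]-3-[2-(4-(benzyloxy)-2-{[4-(benzyloxy)phenyl]methoxy}phenyl)-2-oxoethyl]chroman-4-one (both C3 epimers) | O=C(CC1C(=O)c2c(OCc3ccccc3)cc(OCc3ccccc3)cc2O[C@@H]1c1ccc(OCc2ccccc2)cc1)c1ccc(OCc2ccccc2)cc1OCc1ccc(OCc2ccccc2)cc1 | intermediate
12 | aryl-oxocarbenium ion of 11 (phosphate ion pair, cation shown) | O=C(CC1C(=O)c2c(OCc3ccccc3)cc(OCc3ccccc3)cc2O[C@@H]1c1ccc(OCc2ccccc2)cc1)c1ccc(OCc2ccccc2)cc1[O+]=Cc1ccc(OCc2ccccc2)cc1 | intermediate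
13 | (2S,2′S)-7,5′,7′-tris(benzyloxy)-2,2′-bis[4-(benzyloxy)phenyl]-3,3′-bichroman-4,4′-dione, mixture of C3/C3′ epimers | O=C1c2ccc(OCc3ccccc3)cc2O[C@H](c2ccc(OCc3ccccc3)cc2)C1C1C(=O)c2c(OCc3ccccc3)cc(OCc3ccccc3)cc2O[C@@H]1c1ccc(OCc2ccccc2)cc1 | intermediate
14 | (2S,3R,2′S,3′R)-7,5′,7′-tris(benzyloxy)-2,2′-bis[4-(benzyloxy)phenyl]-3,3′-bichroman-4,4′-dione | O=C1c2ccc(OCc3ccccc3)cc2O[C@H](c2ccc(OCc3ccccc3)cc2)[C@H]1[C@H]1C(=O)c2c(OCc3ccccc3)cc(OCc3ccccc3)cc2O[C@@H]1c1ccc(OCc2ccccc2)cc1 | intermediate
15 | (2S,3R,2′S,3′R)-7,5′,7′-trihydroxy-2,2′-bis(4-hydroxyphenyl)-3,3′-bichroman-4,4′-dione | O=C1c2ccc(O)cc2O[C@H](c2ccc(O)cc2)[C@H]1[C@H]1C(=O)c2c(O)cc(O)cc2O[C@@H]1c1ccc(O)cc1 | target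

## Step count and risks

Total step count: 6. Longest linear sequence: 5 steps (steps 1, 3, 4, 5, 6).

Steps most likely to fail:

1. Step 5. Closure within the achiral ion pair with the reduced quinone may outrun the phosphate-controlled pathway (loss of enantiofacial control), and the cations may be hydrolysed before the slow enolization delivers the nucleophile. The fallback uses only known chemistry, sets out from 9 and comes back at 14, and forms the pyranones the classical way (aldol, then O1–C2 closure). The two 4-(benzyloxy)benzyl groups of 9 would be removed with CF3CO2H and pentamethylbenzene in CH2Cl2 at 0 °C to give 1-[4-(benzyloxy)-2-hydroxyphenyl]-4-[2,4-bis(benzyloxy)-6-hydroxyphenyl]butane-1,4-dione F1. Twofold aldol condensation of F1 with 4-(benzyloxy)benzaldehyde (pyrrolidine, EtOH, 60 °C), followed in the same flask by oxa-Michael ring closure, should give the penta-O-benzyl biflavanone stereoisomer mixture F2. Equilibration with K2CO3 in MeOH to the 2,3-trans,2′,3′-trans isomers, chromatographic removal of the meso-like pair and preparative chiral-phase chromatography of the racemic pair would then deliver 14.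

2. Step 4. Proton transfer from the acidic bromoketone to the enolate and addition of the enolate to the bromoketone carbonyl (epoxide formation) may outrun the SN2 displacement. The fallback sets out from 5 (with 7) and comes back at 9. Ketone 5 would be C-acylated with dimethyl carbonate and NaH in THF to methyl 3-[2,4-bis(benzyloxy)-6-{[4-(benzyloxy)phenyl]methoxy}phenyl]-3-oxopropanoate F3. Its soft potassium enolate (K2CO3, acetone, 25 °C) should be alkylated cleanly by 7 to methyl 2-[2,4-bis(benzyloxy)-6-{[4-(benzyloxy)phenyl]methoxy}benzoyl]-4-[4-(benzyloxy)-2-{[4-(benzyloxy)phenyl]methoxy}phenyl]-4-oxobutanoate F4. Krapcho dealkoxycarbonylation (LiCl, wet DMSO, 130 °C) then returns 9.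

3. Step 6. Hydrogenolytic opening of the benzylic ring bonds C2–O1 and C2′–O1′ may compete with the slow removal of the hindered 5′-O-benzyl group. The fallback sets out from 14 and comes back at 15 without hydrogen: Lewis-acid debenzylation with BCl3 and pentamethylbenzene as cation scavenger in CH2Cl2 at −78 °C, then methanol quench. No new compound is formed on the way (F0).

Further compounds

F1 | step 5 | 1-[4-(benzyloxy)-2-hydroxyphenyl]-4-[2,4-bis(benzyloxy)-6-hydroxyphenyl]butane-1,4-dione | O=C(CCC(=O)c1c(O)cc(OCc2ccccc2)cc1OCc1ccccc1)c1ccc(OCc2ccccc2)cc1O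
F2 | step 5 | 7,5′,7′-tris(benzyloxy)-2,2′-bis[4-(benzyloxy)phenyl]-3,3′-bichroman-4,4′-dione, mixture of stereoisomers | O=C1c2ccc(OCc3ccccc3)cc2OC(c2ccc(OCc3ccccc3)cc2)C1C1C(=O)c2c(OCc3ccccc3)cc(OCc3ccccc3)cc2OC1c1ccc(OCc2ccccc2)cc1
F3 | step 4 | methyl 3-[2,4-bis(benzyloxy)-6-{[4-(benzyloxy)phenyl]methoxy}phenyl]-3-oxopropanoate | COC(=O)CC(=O)c1c(OCc2ccccc2)cc(OCc2ccccc2)cc1OCc1ccc(OCc2ccccc2)cc1
F4 | step 4 | methyl 2-[2,4-bis(benzyloxy)-6-{[4-(benzyloxy)phenyl]methoxy}benzoyl]-4-[4-(benzyloxy)-2-{[4-(benzyloxy)phenyl]methoxy}phenyl]-4-oxobutanoate | COC(=O)C(CC(=O)c1ccc(OCc2ccccc2)cc1OCc1ccc(OCc2ccccc2)cc1)C(=O)c1c(OCc2ccccc2)cc(OCc2ccccc2)cc1OCc1ccc(OCc2ccccc2)cc1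
F0 | step 6 | none | none
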